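The benzene ring (C1 CHO, C2 side chain, C3 OH, C4 OMe, C5 H, C6 OH; side chain C1′, C2′) is disconnected at C1–C2 and C4–C5. The route exploits the 1,5-relationship between ring carbon C4 and the C2′ oxygen: C4, C3, C2, C1′ and C2′ with that oxygen are carried as one δ-lactone ring, (R)-6-undecyl-5,6-dihydropyran-2-one, whereas C1, C6 and C5 come from methyl acetoacetate. A single Michael–Claisen operation forges both bonds, closes the carbocycle with the 4,6-dioxygen pattern and the C1 carbon in place, and releases the (R)-carbinol. Aromatisation, C4 O-methylation, para-hydroxylation at C3 and redox adjustment at C1 complete the synthesis.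

Key step: step 4

Remark on the chemistry: the allylborane is specified by its terpene source, (+)-α-pinene, because sign conventions for this reagent vary; the ring stereocentre formed in step 4 is drawn for anti addition and is destroyed in step 5, so the route does not depend on it.

Step 1
Reactants: 1 dodecanal
Product: 2 (R)-pentadec-1-en-4-ol
Conditions: dIpc2B(allyl) [B-allyldiisopinocampheylborane made from (+)-α-pinene, salt-free solution, 1.2 equiv], Et2O, −78 °C; then 3 M NaOH, 30% H2O2, 0 °C → rt
Reagents that add atoms: B-allyldiisopinocampheylborane from (+)-α-pinene, C=CCB([C@@H]1C[C@@H]2C[C@H]([C@H]1C)C2(C)C)[C@@H]1C[C@@H]2C[C@H]([C@H]1C)C2(C)C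
Why: Brown allylboration through a closed chair transition state in which the (+)-α-pinene-derived isopinocampheyl groups expose the Si face of the aldehyde, so allyl transfer should give the (R)-carbinol (allyl outranks undecyl in the descriptor).

Step 2
Reactants: 2 (R)-pentadec-1-en-4-ol; 3 acryloyl chloride
Product: 4 (R)-pentadec-1-en-4-yl prop-2-enoate
Conditions: 3 (1.5 equiv), Et3N, DMAP (cat.), CH2Cl2, 0 °C
Reagents that add atoms: none
Why: DMAP-catalysed O-acylation of a secondary alcohol by an acid chloride is fast at 0 °C and does not involve the carbinol carbon, so the configuration is retained.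

Step 3
Reactants: 4 (R)-pentadec-1-en-4-yl prop-2-enoate
Product: 5 (6R)-6-undecyl-5,6-dihydro-2H-pyran-2-one
Conditions: second-generation Grubbs catalyst RuCl2(=CHPh)(H2IMes)(PCy3) (5 mol %), CH2Cl2 (0.01 M), 40 °C
Reagents that add atoms: none
Why: Ring-closing olefin metathesis of a homoallyl acrylate is a standard entry to 6-substituted 5,6-dihydropyran-2-ones; the carbene loads on the terminal alkene, closes onto the acrylate, and loss of ethylene drives the closure at high dilution.

Step 4
Reactants: 5 (6R)-6-undecyl-5,6-dihydro-2H-pyran-2-one; 6 methyl acetoacetate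
Product: 8 methyl (6R)-2-hydroxy-6-[(2R)-2-hydroxytridecyl]-4-oxocyclohex-1-ene-1-carboxylate, via Michael adduct lactone 7 (not isolated)
Conditions: 6 (1.3 equiv), NaOMe (1.5 equiv), MeOH, 0 °C → rt, then reflux; then 1 M HCl, 0 °C
Reagents that add atoms: none
Why: The sodium enolate of 6 adds through its central carbon to C4 of lactone 5 (future C1–C2 bond) to give adduct 7, proton exchange then makes the terminal methyl enolate available, which attacks the lactone carbonyl (future C4–C5 bond), and collapse of the tetrahedral intermediate cleaves the ring C–O bond, frees the C2′ alkoxide and leaves the product as its 1,3-dione enolate, the thermodynamic sink. The closest known reaction is the alkoxide-mediated acetoacetate/crotonate Michael–Claisen condensation that gives dihydroorsellinates, here run on a cyclic enoate whose leaving group stays tethered. The carbocycle closes in a 6-exo-trig mode, enolate carbon onto the ester carbonyl. The one new stereocentre, the ring carbon that bears the side chain, is set by attack anti to the equatorial undecyl group of the half-chair lactone (trans-4,6 adduct, R as drawn) and is deleted in step 5, so it is not critical. The step needs 1,4- rather than 1,2-addition and Claisen closure rather than eliminative opening of the lactone: the soft, doubly stabilised enolate secures the first, and the axial position of the new C4 substituent in the trans adduct, which holds the methyl ketone over the lactone carbonyl, favours the second. The carbinol carbon is never alpha to a carbonyl group, so its R configuration is carried through unchanged.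

Step 5
Reactants: 8 methyl (6R)-2-hydroxy-6-[(2R)-2-hydroxytridecyl]-4-oxocyclohex-1-ene-1-carboxylate
Product: 11 (3R)-6,8-dihydroxy-3-undecyl-3,4-dihydro-1H-isochromen-1-one, via bromodione 9 (not isolated), via methyl resorcylate 10 (not isolated)
Conditions: Br2 (1.0 equiv), DMF, 0 °C, then 80 °C; then TsOH·H2O (cat.), toluene, reflux
Reagents that add atoms: none
Why: Halogenation–dehydrohalogenation aromatisation of a cyclohexane-1,3-dione: bromine attacks the enolised carbon between the two carbonyls (9), heating expels HBr to give resorcylate 10 with loss of the ring stereocentre, and the δ-hydroxy ester then closes to the six-membered lactone under acid catalysis by acyl–oxygen exchange, which leaves the carbinol centre untouched.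

Step 6
Reactants: 11 (3R)-6,8-dihydroxy-3-undecyl-3,4-dihydro-1H-isochromen-1-one
Product: 12 (3R)-8-hydroxy-6-methoxy-3-undecyl-3,4-dihydro-1H-isochromen-1-one
Conditions: MeI (1.1 equiv), K2CO3 (1.1 equiv), acetone, rt
Reagents that add atoms: iodomethane, CI
Why: Williamson etherification; the 8-OH is tied up in a hydrogen bond to the lactone carbonyl and is the poorer nucleophile, so one equivalent of MeI should methylate only the 6-OH (ring carbon C4 of the target).

Step 7
Reactants: 12 (3R)-8-hydroxy-6-methoxy-3-undecyl-3,4-dihydro-1H-isochromen-1-one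
Product: 14 (3R)-5,8-dihydroxy-6-methoxy-3-undecyl-3,4-dihydro-1H-isochromen-1-one, via aryl sulfate 13 (not isolated)
Conditions: K2S2O8 (1.2 equiv), 2 M NaOH, pyridine, 5 °C → rt, argon; then 6 M HCl, 90 °C
Reagents that add atoms: potassium peroxodisulfate, [K+].[K+].[O-]S(=O)(=O)OOS(=O)(=O)[O-]
Why: Elbs persulfate oxidation: the phenoxide attacks a peroxide oxygen of peroxodisulfate through its para carbon (C5 of the lactone, C3 of the target, the only free para position) to give aryl sulfate 13, which hot acid hydrolyses to the hydroquinone while re-closing any lactone opened by the alkali.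

Step 8
Reactants: 14 (3R)-5,8-dihydroxy-6-methoxy-3-undecyl-3,4-dihydro-1H-isochromen-1-one
Product: 15 (3R)-5,8-bis(benzyloxy)-6-methoxy-3-undecyl-3,4-dihydro-1H-isochromen-1-one
Conditions: BnBr (2.5 equiv), K2CO3, DMF, 60 °C, argon
Reagents that add atoms: benzyl bromide, BrCc1ccccc1
Why: Double Williamson benzylation in warm DMF is forcing enough to alkylate the chelated 8-OH as well as the free 5-OH, and exclusion of air keeps the hydroquinone from oxidising before it is capped.

Step 9
Reactants: 15 (3R)-5,8-bis(benzyloxy)-6-methoxy-3-undecyl-3,4-dihydro-1H-isochromen-1-one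
Product: 16 (2R)-1-[3,6-bis(benzyloxy)-2-(hydroxymethyl)-5-methoxyphenyl]tridecan-2-ol
Conditions: LiAlH4, THF, 0 °C → rt; then H2O, 15% NaOH
Reagents that add atoms: none
Why: Hydride reduction of the aryl lactone gives the benzylic alcohol and releases the secondary carbinol without touching the aryl ethers or the stereocentre, and the basic work-up protects the acid-sensitive dialkoxybenzyl alcohol.

Step 10
Reactants: 16 (2R)-1-[3,6-bis(benzyloxy)-2-(hydroxymethyl)-5-methoxyphenyl]tridecan-2-ol
Product: 18 (2R)-1-[3,6-bis(benzyloxy)-2-({[tert-butyl(dimethyl)silyl]oxy}methyl)-5-methoxyphenyl]tridecan-2-yl acetate, via mono-silyl ether 17 (not isolated)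
Conditions: TBSCl (1.1 equiv), Et3N, DMAP (cat.), CH2Cl2, 0 °C → rt; then Ac2O, rt
Reagents that add atoms: tert-butyldimethylsilyl chloride, CC(C)(C)[Si](C)(C)Cl; acetic anhydride, CC(=O)OC(C)=O
Why: TBSCl with Et3N/DMAP discriminates sterically in favour of the primary benzylic hydroxyl, after which Ac2O added to the same pot acetylates the remaining secondary alcohol under DMAP catalysis with retention.

Step 11
Reactants: 18 (2R)-1-[3,6-bis(benzyloxy)-2-({[tert-butyl(dimethyl)silyl]oxy}methyl)-5-methoxyphenyl]tridecan-2-yl acetate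
Product: 19 (2R)-1-[3,6-bis(benzyloxy)-2-(hydroxymethyl)-5-methoxyphenyl]tridecan-2-yl acetate
Conditions: Bu4NF, AcOH (1:1), THF, 0 °C → rt
Reagents that add atoms: none
Why: Fluoride cleaves the Si–O bond selectively, and buffering with acetic acid keeps the medium near neutral so that the secondary acetate neither hydrolyses nor migrates and the electron-rich benzylic alcohol does not ionise.

Step 12
Reactants: 19 (2R)-1-[3,6-bis(benzyloxy)-2-(hydroxymethyl)-5-methoxyphenyl]tridecan-2-yl acetate
Product: 20 (2R)-1-[3,6-bis(benzyloxy)-2-formyl-5-methoxyphenyl]tridecan-2-yl acetate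
Conditions: MnO2 (activated, excess), CH2Cl2, rt
Reagents that add atoms: none
Why: Activated MnO2 oxidises the electron-rich benzylic alcohol to the aldehyde and stops there, leaving the acetate and the aryl ethers untouched.

Step 13
Reactants: 20 (2R)-1-[3,6-bis(benzyloxy)-2-formyl-5-methoxyphenyl]tridecan-2-yl acetate
Product: 21 (2R)-1-(2-formyl-3,6-dihydroxy-5-methoxyphenyl)tridecan-2-yl acetate
Conditions: H2 (1 atm), Pd/C (10 wt %), EtOAc, rt
Reagents that add atoms: none
Why: Heterogeneous hydrogenolysis cleaves the two aryl benzyl ethers much faster than it reduces the hindered, electron-rich aryl aldehyde, so stopping after uptake of two equivalents of H2 should deliver the target with the acetate and the R centre intact.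

Compound list
1 | dodecanal | CCCCCCCCCCCC=O | starting material
2 | (R)-pentadec-1-en-4-ol | CCCCCCCCCCC[C@H](CC=C)O | intermediate
3 | acryloyl chloride | C=CC(Cl)=O | starting material
4 | (R)-pentadec-1-en-4-yl prop-2-enoate | CCCCCCCCCCC[C@H](CC=C)OC(=O)C=C | intermediate
5 | (6R)-6-undecyl-5,6-dihydro-2H-pyran-2-one | CCCCCCCCCCC[C@@H]1CC=CC(=O)O1 | intermediate
6 | methyl acetoacetate | COC(=O)CC(C)=O | starting material
7 | methyl 3-oxo-2-[(4R,6R)-2-oxo-6-undecyloxan-4-yl]butanoate (Michael adduct, side-chain alpha carbon unassigned, not isolated) | CCCCCCCCCCC[C@@H]1C[C@@H](C(C(C)=O)C(=O)OC)CC(=O)O1 | intermediate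
8 | methyl (6R)-2-hydroxy-6-[(2R)-2-hydroxytridecyl]-4-oxocyclohex-1-ene-1-carboxylate | COC(=O)C1=C(O)CC(=O)C[C@H]1C[C@H](O)CCCCCCCCCCC | intermediate
9 | methyl (6R)-3-bromo-2-hydroxy-6-[(2R)-2-hydroxytridecyl]-4-oxocyclohex-1-ene-1-carboxylate (bromodione, C3 epimers, not isolated) | COC(=O)C1=C(O)C(Br)C(=O)C[C@H]1C[C@H](O)CCCCCCCCCCC | intermediate
10 | methyl 2,4-dihydroxy-6-[(2R)-2-hydroxytridecyl]benzoate (not isolated) | CCCCCCCCCCC[C@H](Cc1cc(O)cc(O)c1C(=O)OC)O | intermediate
11 | (3R)-6,8-dihydroxy-3-undecyl-3,4-dihydro-1H-isochromen-1-one | CCCCCCCCCCC[C@@H]1Cc2cc(O)cc(O)c2C(=O)O1 | intermediate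
12 | (3R)-8-hydroxy-6-methoxy-3-undecyl-3,4-dihydro-1H-isochromen-1-one | CCCCCCCCCCC[C@@H]1Cc2cc(OC)cc(O)c2C(=O)O1 | intermediate
13 | (3R)-8-hydroxy-6-methoxy-1-oxo-3-undecyl-3,4-dihydro-1H-isochromen-5-yl hydrogen sulfate (present as its salt, not isolated) | CCCCCCCCCCC[C@@H]1Cc2c(OS(=O)(=O)O)c(OC)cc(O)c2C(=O)O1 | intermediate
14 | (3R)-5,8-dihydroxy-6-methoxy-3-undecyl-3,4-dihydro-1H-isochromen-1-one | CCCCCCCCCCC[C@@H]1Cc2c(O)c(OC)cc(O)c2C(=O)O1 | intermediate
15 | (3R)-5,8-bis(benzyloxy)-6-methoxy-3-undecyl-3,4-dihydro-1H-isochromen-1-one | CCCCCCCCCCC[C@@H]1Cc2c(OCc3ccccc3)c(OC)cc(OCc3ccccc3)c2C(=O)O1 | intermediate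
16 | (2R)-1-[3,6-bis(benzyloxy)-2-(hydroxymethyl)-5-methoxyphenyl]tridecan-2-ol | CCCCCCCCCCC[C@H](Cc1c(OCc2ccccc2)c(OC)cc(OCc2ccccc2)c1CO)O | intermediate
17 | (2R)-1-[3,6-bis(benzyloxy)-2-({[tert-butyl(dimethyl)silyl]oxy}methyl)-5-methoxyphenyl]tridecan-2-ol (not isolated) | CCCCCCCCCCC[C@H](Cc1c(OCc2ccccc2)c(OC)cc(OCc2ccccc2)c1CO[Si](C)(C)C(C)(C)C)O | intermediate
18 | (2R)-1-[3,6-bis(benzyloxy)-2-({[tert-butyl(dimethyl)silyl]oxy}methyl)-5-methoxyphenyl]tridecan-2-yl acetate | CCCCCCCCCCC[C@H](Cc1c(OCc2ccccc2)c(OC)cc(OCc2ccccc2)c1CO[Si](C)(C)C(C)(C)C)OC(C)=O | intermediate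
19 | (2R)-1-[3,6-bis(benzyloxy)-2-(hydroxymethyl)-5-methoxyphenyl]tridecan-2-yl acetate | CCCCCCCCCCC[C@H](Cc1c(OCc2ccccc2)c(OC)cc(OCc2ccccc2)c1CO)OC(C)=O | intermediate
20 | (2R)-1-[3,6-bis(benzyloxy)-2-formyl-5-methoxyphenyl]tridecan-2-yl acetate | CCCCCCCCCCC[C@H](Cc1c(OCc2ccccc2)c(OC)cc(OCc2ccccc2)c1C=O)OC(C)=O | intermediate
21 | (2R)-1-(2-formyl-3,6-dihydroxy-5-methoxyphenyl)tridecan-2-yl acetate | CCCCCCCCCCC[C@H](Cc1c(O)c(OC)cc(O)c1C=O)OC(C)=O | target

Total step count: 13. Longest linear sequence: 13 steps, from dodecanal 1 to target 21.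

Steps most likely to fail

Step 4. The base may deprotonate the lactone at its γ-carbon and eliminate the carboxylate, opening the ring to a dienoate, or the sequence may stall after conjugate addition without Claisen closure. The fallback keeps the same two bond formations but runs them on the open-chain enoate type for which the condensation is established. It sets out from 2: silylation (TBSCl, imidazole, DMF) gives tert-butyl(dimethyl){[(4R)-pentadec-1-en-4-yl]oxy}silane F1. Cross-metathesis with methyl acrylate (second-generation Hoveyda–Grubbs catalyst RuCl2(=CH-C6H4-2-OiPr)(H2IMes), CH2Cl2, 40 °C) gives methyl (2E,5R)-5-{[tert-butyl(dimethyl)silyl]oxy}hexadec-2-enoate F2. Condensation with 6 (NaOMe, MeOH, reflux) gives methyl 6-[(2R)-2-{[tert-butyl(dimethyl)silyl]oxy}tridecyl]-2-hydroxy-4-oxocyclohex-1-ene-1-carboxylate F3 as ring epimers. Aromatisation as in step 5 (Br2, DMF, 0 °C then 80 °C) gives methyl 6-[(2R)-2-{[tert-butyl(dimethyl)silyl]oxy}tridecyl]-2,4-dihydroxybenzoate F4. HF·pyridine in THF followed by TsOH·H2O in refluxing toluene removes the silyl group and lactonises, so the fallback comes back to the route at 11.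

Step 7. Conversion in the persulfate oxidation may be low, the electron-rich phenoxide may be over-oxidised to polymeric material, and the lipophilic substrate may dissolve poorly in the aqueous base. The fallback introduces the oxygen by halogenation and boron chemistry and sets out from 12. Benzylation (BnBr, K2CO3, DMF, 60 °C) gives (3R)-8-(benzyloxy)-6-methoxy-3-undecyl-3,4-dihydro-1H-isochromen-1-one F5. NBS in MeCN at 0 °C should brominate para to the benzyloxy group, away from the position flanked by two alkoxy groups, to give (3R)-8-(benzyloxy)-5-bromo-6-methoxy-3-undecyl-3,4-dihydro-1H-isochromen-1-one F6. Miyaura borylation (B2pin2, Pd(OAc)2, SPhos, KOAc, dioxane, 90 °C) gives (3R)-8-(benzyloxy)-6-methoxy-5-(4,4,5,5-tetramethyl-1,3,2-dioxaborolan-2-yl)-3-undecyl-3,4-dihydro-1H-isochromen-1-one F7. Oxidation (NaBO3·4H2O, THF/H2O, rt) gives (3R)-8-(benzyloxy)-5-hydroxy-6-methoxy-3-undecyl-3,4-dihydro-1H-isochromen-1-one F8. Benzylation under the conditions of step 8 returns to the route at 15.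

Step 5. Bromine may substitute the newly formed resorcinol ring, and the HBr generated in hot DMF may substitute or oxidise the free secondary alcohol. The fallback uses an oxidative aromatisation that also installs the methyl ether and sets out from 8. Iodine (2 equiv) in refluxing MeOH should form the vinylogous methyl ester at the unhindered carbonyl remote from the ester and then aromatise, giving methyl 2-hydroxy-6-[(2R)-2-hydroxytridecyl]-4-methoxybenzoate F9. TsOH·H2O (cat.) in refluxing toluene then lactonises, and the fallback rejoins the route at 12, so step 6 is not needed.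

Further compounds
F1 | step 4 | tert-butyl(dimethyl){[(4R)-pentadec-1-en-4-yl]oxy}silane | CCCCCCCCCCC[C@H](CC=C)O[Si](C)(C)C(C)(C)C
F2 | step 4 | methyl (2E,5R)-5-{[tert-butyl(dimethyl)silyl]oxy}hexadec-2-enoate | CCCCCCCCCCC[C@H](C/C=C/C(=O)OC)O[Si](C)(C)C(C)(C)C
F3 | step 4 | methyl 6-[(2R)-2-{[tert-butyl(dimethyl)silyl]oxy}tridecyl]-2-hydroxy-4-oxocyclohex-1-ene-1-carboxylate (ring epimers) | COC(=O)C1=C(O)CC(=O)CC1C[C@H](O[Si](C)(C)C(C)(C)C)CCCCCCCCCCC
F4 | step 4 | methyl 6-[(2R)-2-{[tert-butyl(dimethyl)silyl]oxy}tridecyl]-2,4-dihydroxybenzoate | CCCCCCCCCCC[C@H](Cc1cc(O)cc(O)c1C(=O)OC)O[Si](C)(C)C(C)(C)C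
F5 | step 7 | (3R)-8-(benzyloxy)-6-methoxy-3-undecyl-3,4-dihydro-1H-isochromen-1-one | CCCCCCCCCCC[C@@H]1Cc2cc(OC)cc(OCc3ccccc3)c2C(=O)O1
F6 | step 7 | (3R)-8-(benzyloxy)-5-bromo-6-methoxy-3-undecyl-3,4-dihydro-1H-isochromen-1-one | CCCCCCCCCCC[C@@H]1Cc2c(Br)c(OC)cc(OCc3ccccc3)c2C(=O)O1
F7 | step 7 | (3R)-8-(benzyloxy)-6-methoxy-5-(4,4,5,5-tetramethyl-1,3,2-dioxaborolan-2-yl)-3-undecyl-3,4-dihydro-1H-isochromen-1-one | CCCCCCCCCCC[C@@H]1Cc2c(B3OC(C)(C)C(C)(C)O3)c(OC)cc(OCc3ccccc3)c2C(=O)O1
F8 | step 7 | (3R)-8-(benzyloxy)-5-hydroxy-6-methoxy-3-undecyl-3,4-dihydro-1H-isochromen-1-one | CCCCCCCCCCC[C@@H]1Cc2c(O)c(OC)cc(OCc3ccccc3)c2C(=O)O1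
F9 | step 5 | methyl 2-hydroxy-6-[(2R)-2-hydroxytridecyl]-4-methoxybenzoate | CCCCCCCCCCC[C@H](Cc1cc(OC)cc(O)c1C(=O)OC)O
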